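(All runs were computed for substances that don't exist; the scatter is artificial.)

Turn the question round.

all flasks: starting complex 0.050 M
- Monday's: incoming ligand 0.080 M; leaving ligand 0.025 M; run made earlier
- Thursday's: incoming ligand 0.24 M; leaving ligand 0.025 M; run made earlier
- zeta: incoming ligand 0.0600 M; leaving ligand 0.0250 M; time 2.0 min
- theta: incoming ligand 0.0750 M; leaving ligand 0.0250 M; time 2.0 min
- alpha: incoming ligand 0.150 M; leaving ligand 0.0250 M; time 2.0 min

- Monday's (time / s: complex with two exchanged / %, complex with one exchanged / %, starting complex / %): 15.0: 1.3, 9.3, 89.7; 30.0: 4.8, 15.2, 80.5; 50.0: 10.2, 18.2, 71.2; 60.0: 13.0, 19.1, 67.9; 80.0: 17.4, 20.7, 61.4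
- Thursday's (time / s: complex with two exchanged / %, complex with one exchanged / %, starting complex / %): 10.0: 4.9, 15.1, 79.8; 20.0: 15.1, 20.0, 65.0; 40.0: 36.5, 19.8, 44.3; 60.0: 52.4, 16.3, 31.4; 80.0: 64.5, 12.1, 23.0

(readings scatter by 0.3 percentage points)

- leaving ligand is meant together with its crystals
- solid, in amounts per volume of the solution: crystals
- steps thought possible: starting complex + incoming ligand -> leaving ligand + complex with one exchanged; complex with one exchanged + incoming ligand -> leaving ligand + complex with two exchanged; crystals <-> leaving ligand; incoming ligand -> decomposed reagent

1. which of these holds the largest part of the starting complex at the end of zeta (complex with two exchanged / starting complex / complex with one exchanged)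
2. which of these holds the largest part of the starting complex at the end of theta (complex with two exchanged / starting complex / complex with one exchanged)
3. which of these holds the largest part of the starting complex at the end of alpha (complex with two exchanged / starting complex / complex with one exchanged)
4. complex with two exchanged at the end of zeta, in percent of the starting complex charged

Ask what complex with two exchanged needs in order to pass starting complex. The fractions of the charge sum to one, and each complex with two exchanged has taken two ligands, so the uptake per complex is one minus the starting fraction plus the two-exchanged fraction. At the crossing that is exactly one equivalent.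

Monday's and Thursday's runs seem to walk one path: Monday's 61.4% left with 17.4% two-exchanged lies between Thursday's 65.0% with 15.1% and 44.3% with 36.5%. So I take incoming ligand concentration summed over time, the dose, as the clock. Thursday's readings cross near 45.4 s. That run is nearly pseudo-first-order, so the ligand loss is a correction: taking half of the one equivalent as the mean loss leaves 0.896 of its charge. This gives the crossing dose 9.76 M·s.

No listed step makes incoming ligand, so in these flasks the dose stays under charge times time. In zeta that ceiling is 0.737 of the crossing dose, and in theta 0.922, so I keep starting complex ahead of two-exchanged in both. In alpha, before the crossing, incoming ligand stays above its charge minus one equivalent, apart from any decay of its own; that floor gives 1.23, so I expect alpha to cross. The highest reading of complex with one exchanged is 20.7%, so I leave it out of the race.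

The forecast agrees: starting complex in zeta, starting complex in theta, complex with two exchanged in alpha, and 18.4% for zeta (16.5% to 20%): “Ligand depletion strongly slows zeta and theta, so the starting complex stays largest there.”

    starting complex + incoming ligand → leaving ligand + complex with one exchanged (k = 0.0970 M⁻¹ s⁻¹)
    complex with one exchanged + incoming ligand → leaving ligand + complex with two exchanged (k = 0.260 M⁻¹ s⁻¹)
    crystals ⇌ leaving ligand, rate k3*(cs3 - [leaving ligand]) while solid is left; crystals form when [leaving ligand] > cs3 (solubility = 4.30 mM, k = 0.340 s⁻¹)
    incoming ligand → decomposed reagent (k = 8.70 × 10⁻⁴ s⁻¹)

Zeta ends at 18.1%, with starting complex leading at 61.5%; theta's lead is starting complex and alpha's complex with two exchanged. Moved alone, an incoming ligand charge of 0.0484 M or 0.0712 M shifts zeta's answer by 5 points, outside the forecast's range. Zeta's incoming ligand stood at 67.9% of its charge halfway and 46% at the end, so its dose was about 5.07 M·s, which is 0.519 of the crossing dose.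

Charge zeta with 0.24 M of incoming ligand instead: the floor gives 2.33 crossing doses, so it should cross. It ends with complex with two exchanged at 79.6% and 13% of starting complex left.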